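## Retrosynthetic overview

1. The last bond is C4a–aryl (the five-membered ring). It is made by intramolecular Michael addition of the ring-fusion enol to an aryl quinone, which is unmasked from a 2,5-dimethoxyphenyl group.
2. The C9a–prenyl bond comes from a decarboxylative O-to-C prenyl shift of a β-keto prenyl ester, anti to the neighbouring aryl group.
3. The cyclohexene ring comes from a catalyst-controlled [4+2] of a quinone prenyl ester with an (E)-1-aryl-3-methylbutadiene. The ester makes the substituted quinone C=C the reacting one and carries the prenyl group.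
4. The quinone ester is made from gentisic acid and prenyl bromide; the diene from 2-bromo-1,4-dimethoxybenzene and isoprene.
5. Ring order: the enedione ring and the arene are bought; the cyclohexene forms first and the cyclopentane second, both in the same flask.

Assumption: the pybox ligand enantiomer is the one that gives the 5R cycloadduct (a test run shows which); names use naphthalene locants for 8–10 and fluorene locants for 11, and the SMILES are authoritative.

## Route

Step 1
Reactants: 1 2,5-dihydroxybenzoic acid; 2 1-bromo-3-methylbut-2-ene
Product: 3 3-methylbut-2-enyl 2,5-dihydroxybenzoate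
Conditions: KHCO3 (1.1 equiv), DMF, 40 °C
Reagents that add atoms: none
Why: Bicarbonate deprotonates only the carboxylic acid, so the carboxylate is alkylated by the primary allylic bromide while both phenols stay free (SN2 carboxylate O-alkylation); no stereocenter is formed.

Step 2
Reactants: 4 2-bromo-1,4-dimethoxybenzene; 5 isoprene
Product: 6 2-[(1E)-3-methylbuta-1,3-dienyl]-1,4-dimethoxybenzene
Conditions: Pd(OAc)2 (3 mol %), P(o-tol)3, Et3N, MeCN, 100 °C, sealed tube
Reagents that add atoms: none
Why: The arylpalladium species adds to the unsubstituted vinyl terminus of isoprene and β-hydride elimination gives the conjugated E-diene (Mizoroki–Heck reaction); no stereocenter is formed.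

Step 3
Reactants: 3 3-methylbut-2-enyl 2,5-dihydroxybenzoate
Product: 7 3-methylbut-2-enyl 3,6-dioxocyclohexa-1,4-diene-1-carboxylate
Conditions: Ag2O (2 equiv), Na2SO4, Et2O, 23 °C; filter and use at once
Reagents that add atoms: none
Why: Silver(I) oxide dehydrogenates the hydroquinone under neutral anhydrous conditions that leave the prenyl ester untouched (hydroquinone-to-quinone oxidation); no stereocenter is formed.

Step 4
Reactants: 7 3-methylbut-2-enyl 3,6-dioxocyclohexa-1,4-diene-1-carboxylate; 6 2-[(1E)-3-methylbuta-1,3-dienyl]-1,4-dimethoxybenzene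
Product: 11 (4aR,9R,9aS)-5,8-dihydroxy-11-methyl-9a-(3-methylbut-2-enyl)-9,9a-dihydro-4aH-4a,9-prop[1]enofluorene-1,4-dione (CNP0166383.1), via cycloadduct prenyl ester 8 (not isolated), via C-prenyl enedione 9 (not isolated), via aryl quinone 10 (not isolated)
Conditions: one flask: (i) Ph-pybox·Sm(OTf)3 (10 mol %, ligand enantiomer giving the 5R cycloadduct), 4 Å MS, THF, −78 to −20 °C; (ii) Pd(PPh3)4 (5 mol %), 23 °C; (iii) CAN (2.6 equiv), MeCN–H2O, 0 °C; (iv) aq NaHCO3, 23 °C
Reagents that add atoms: water (O)
Why: Proposed new method: a four-stage cascade in one flask in which each stage is a known reaction type and only the telescoping is new — the ester makes C2=C3 of 7 the only strongly activated dienophile site and its two-point binding to the chiral Lewis acid fixes C5 as R in a [4+2] that joins the CH2 terminus of 6 to the unsubstituted quinone carbon (ester-directed quinone Diels–Alder reaction); Pd(0) then ionises the prenyl β-keto ester of 8, CO2 leaves and the enolate is C-prenylated at the unhindered allyl terminus anti to the pseudoaxial C5 aryl group, which sets C4a as S whatever the endo/exo outcome of the cycloaddition (Tsuji decarboxylative allylation); CAN turns the dimethoxyarene of 9 into quinone 10 (oxidative demethylation), whose C8a enol adds to the neighbouring quinone carbon on the only face the two-atom tether allows, so that the last stereocenter follows from C5 and the hydroquinone is released without any protecting group (intramolecular Michael addition to a quinone, the carbon counterpart of the cyclodopa ring closure).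

## Compound list

1 | 2,5-dihydroxybenzoic acid (gentisic acid) | O=C(O)c1cc(O)ccc1O | starting material
2 | 1-bromo-3-methylbut-2-ene (prenyl bromide) | CC(C)=CCBr | starting material
3 | 3-methylbut-2-enyl 2,5-dihydroxybenzoate | CC(C)=CCOC(=O)c1cc(O)ccc1O | intermediate
4 | 2-bromo-1,4-dimethoxybenzene | COc1ccc(OC)c(Br)c1 | starting material
5 | isoprene (2-methylbuta-1,3-diene) | C=CC(C)=C | starting material
6 | 2-[(1E)-3-methylbuta-1,3-dienyl]-1,4-dimethoxybenzene | COc1ccc(OC)c(/C=C/C(C)=C)c1 | intermediate
7 | 3-methylbut-2-enyl 3,6-dioxocyclohexa-1,4-diene-1-carboxylate | CC(C)=CCOC(=O)C1=CC(=O)C=CC1=O | intermediate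
8 | 3-methylbut-2-enyl (4aR,5R,8aR)-5-(2,5-dimethoxyphenyl)-7-methyl-1,4-dioxo-1,4,4a,5,8,8a-hexahydronaphthalene-4a-carboxylate | CC(C)=CCOC(=O)[C@@]12C(=O)C=CC(=O)[C@@H]1CC(C)=C[C@@H]2c1cc(OC)ccc1OC | intermediate
9 | (4aS,5R,8aR)-5-(2,5-dimethoxyphenyl)-7-methyl-4a-(3-methylbut-2-enyl)-4a,5,8,8a-tetrahydronaphthalene-1,4-dione | CC(C)=CC[C@@]12C(=O)C=CC(=O)[C@@H]1CC(C)=C[C@@H]2c1cc(OC)ccc1OC | intermediate
10 | (4aS,5R,8aR)-5-(3,6-dioxocyclohexa-1,4-dienyl)-7-methyl-4a-(3-methylbut-2-enyl)-4a,5,8,8a-tetrahydronaphthalene-1,4-dione | CC(C)=CC[C@@]12C(=O)C=CC(=O)[C@@H]1CC(C)=C[C@@H]2C1=CC(=O)C=CC1=O | intermediate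
11 | (4aR,9R,9aS)-5,8-dihydroxy-11-methyl-9a-(3-methylbut-2-enyl)-9,9a-dihydro-4aH-4a,9-prop[1]enofluorene-1,4-dione (CNP0166383.1) | CC(C)=CC[C@@]12C(=O)C=CC(=O)[C@@]13CC(C)=C[C@@H]2c1c(O)ccc(O)c13 | target

## Step count and risks

Total step count: 4. Longest linear sequence: 3 steps (steps 1, 3 and 4).

The three steps most likely to fail, most risky first:

Step 4. The weak points are the prenyl transfer and the final ring closure. The prenyl transfer may give branched or O-prenylated product, or the enolate may be protonated and the ring aromatise. The closure onto the quinone is a 5-endo addition. Four stages must also tolerate each other without isolation. The fallback replaces direct prenyl transfer by allyl transfer followed by olefin cross-metathesis, with isolation after each stage. It sets out from 1: KHCO3 and allyl bromide give allyl 2,5-dihydroxybenzoate F1, and Ag2O gives allyl 3,6-dioxocyclohexa-1,4-diene-1-carboxylate F2. The same catalysed cycloaddition with 6 gives the allyl ester cycloadduct F3, and Pd(PPh3)4 gives the 4a-allyl enedione F4; the unsubstituted allyl group has no regiochemical ambiguity and recombines faster. Cross-metathesis with 2-methylbut-2-ene (Grubbs second-generation catalyst) turns the allyl into the prenyl group. The fallback comes back to the route at 9, which is treated with CAN and then NaHCO3 as in the last two stages of step 4.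

Step 3. Quinone ester 7 may dimerise or hydrate before it is used. The fallback does not accumulate 7: 3 is oxidised with Ag2O in the presence of 6 and the chiral Lewis acid, so that the quinone ester is trapped by cycloaddition as it forms. It sets out from 3 and comes back to the route at 8, which is carried on with Pd(0), CAN and NaHCO3. This fallback makes no new compound (F0).

Step 2. The Heck reaction of the electron-rich bromide with volatile isoprene may give low conversion or regioisomeric dienes. The fallback builds the diene by carbonyl addition and dehydration instead of cross-coupling. It sets out from 4: bromine–lithium exchange (n-BuLi, THF, −78 °C) and addition to 3-methylbut-2-enal give 1-(2,5-dimethoxyphenyl)-3-methylbut-2-en-1-ol F5 (racemic). Acid-catalysed 1,4-dehydration (cat. TsOH, toluene) then gives the E-diene, and the fallback comes back to the route at 6.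

Further compounds
F1 | step 4 | allyl 2,5-dihydroxybenzoate | C=CCOC(=O)c1cc(O)ccc1O
F2 | step 4 | allyl 3,6-dioxocyclohexa-1,4-diene-1-carboxylate | C=CCOC(=O)C1=CC(=O)C=CC1=O
F3 | step 4 | allyl (4aR,5R,8aR)-5-(2,5-dimethoxyphenyl)-7-methyl-1,4-dioxo-1,4,4a,5,8,8a-hexahydronaphthalene-4a-carboxylate | C=CCOC(=O)[C@@]12C(=O)C=CC(=O)[C@@H]1CC(C)=C[C@@H]2c1cc(OC)ccc1OC
F4 | step 4 | (4aS,5R,8aR)-4a-allyl-5-(2,5-dimethoxyphenyl)-7-methyl-4a,5,8,8a-tetrahydronaphthalene-1,4-dione | C=CC[C@@]12C(=O)C=CC(=O)[C@@H]1CC(C)=C[C@@H]2c1cc(OC)ccc1OC
F0 | step 3 | none | none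
F5 | step 2 | 1-(2,5-dimethoxyphenyl)-3-methylbut-2-en-1-ol (racemic) | COc1ccc(OC)c(C(O)C=C(C)C)c1
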